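**Retrosynthetic overview**
- The strategy rests on the right trans-fused bicycle: oxepane (O21, C20, C19, C18, C17, C16, C22) fused to cyclohexane (C15, C16, C22, C23, C24, C25). It maps onto an open chain with C19/C20 and C16/C22 epoxides and a C15=C25 enol ether.
- The left bicycle (oxepane O6, C7–C11, C5; cyclohexane C2–C5, C11, C12) has the same pattern and the same absolute configuration, so both halves come from one (R,R,R)-diepoxide of geranylacetone.
- Endgame: target ⇐ C8 silyl ether removal ⇐ C19/C25 diacetate ⇐ equatorial MeMgBr addition to the C25 ketone.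
- Key disconnection: O21–C20 and C15–C16, opened to a diepoxy (Z)-triethylsilyl enol ether. The enol ether comes from the C14=C15 enone, made by aldol addition of the diepoxy ketone enolate to the left-half C14 aldehyde, elimination, then 1,4-hydrosilylation.
- Ring order: left oxepane and cyclohexanone first (step 5, same cascade on a simple chain), right oxepane and cyclohexanone last (step 13).

Key step: step 13

Assumption: skeleton atoms are numbered C1–C25 in the order of the target SMILES, leaving out methyl, hydroxyl and acetoxy groups; aldehyde 3 is taken as a catalogue compound.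

**Step 1**
Reactants: 1 geranylacetone, (5E)-6,10-dimethylundeca-5,9-dien-2-one
Product: 2 (5R,6R,9R)-5,6:9,10-diepoxy-6,10-dimethylundecan-2-one
Conditions: D-fructose-derived Shi ketone (1,2:4,5-di-O-isopropylidene-β-D-erythro-2,3-hexodiulo-2,6-pyranose, 0.3 equiv per alkene), Oxone (2KHSO5·KHSO4·K2SO4), K2CO3, Bu4NHSO4, MeCN/CH2(OMe)2, aq Na2B4O7/Na2EDTA, 0 °C
Reagents that add atoms: potassium peroxymonosulfate (Oxone), [K+].[O-]S(=O)(=O)OO
Why: Shi asymmetric epoxidation, in which the chiral dioxirane should deliver oxygen through a spiro transition state to the same face of both trisubstituted alkenes, setting all three epoxide carbons R (later C5, C11, C8 and C22, C16, C19), while the basic buffer keeps the epoxy ketone from cyclising.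

**Step 2**
Reactants: 2 (5R,6R,9R)-5,6:9,10-diepoxy-6,10-dimethylundecan-2-one; 3 2-[(4-methoxybenzyl)oxy]acetaldehyde
Product: 5 (7R,8R,11R)-7,8:11,12-diepoxy-2-hydroxy-1-[(4-methoxybenzyl)oxy]-8,12-dimethyltridecan-4-one (both C2 carbinol epimers), via sodium enolate 4 (not isolated)
Conditions: NaN(SiMe3)2, THF, −78 °C (2 added to the base); then 3 (1.5 equiv), −78 °C; AcOH quench at −78 °C
Reagents that add atoms: none
Why: kinetic deprotonation of the methyl ketone at CH3 by the hindered silylamide gives the sodium enolate, which should undergo crossed aldol addition to the electrophilic α-alkoxy aldehyde at −78 °C, where trisubstituted epoxides are inert to the amide and the enolate; the carbinol centre is removed in step 3, so its configuration does not matter.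

**Step 3**
Reactants: 5 (7R,8R,11R)-7,8:11,12-diepoxy-2-hydroxy-1-[(4-methoxybenzyl)oxy]-8,12-dimethyltridecan-4-one
Product: 7 (2E,7R,8R,11R)-7,8:11,12-diepoxy-1-[(4-methoxybenzyl)oxy]-8,12-dimethyltridec-2-en-4-one, via mesylate 6 (not isolated)
Conditions: MsCl, Et3N, CH2Cl2, 0 °C to rt
Reagents that add atoms: none
Why: mesylation and E1cB elimination of the β-mesyloxy ketone should give the conjugated (E)-enone under non-acidic conditions that spare both epoxides and the PMB ether.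

**Step 4**
Reactants: 7 (2E,7R,8R,11R)-7,8:11,12-diepoxy-1-[(4-methoxybenzyl)oxy]-8,12-dimethyltridec-2-en-4-one
Product: 8 (3Z,7R,8R,11R)-7,8:11,12-diepoxy-1-[(4-methoxybenzyl)oxy]-8,12-dimethyl-4-(triethylsilyloxy)tridec-3-ene
Conditions: RhCl(PPh3)3 (2 mol%), Et3SiH, THF, 50 °C
Reagents that add atoms: triethylsilane, CC[SiH](CC)CC
Why: rhodium-catalysed 1,4-hydrosilylation of the s-cis enone puts hydride on the β-carbon and silicon on oxygen, so the enol ether should form only at C12=C2 and with (Z) geometry (chain cis to OSi), under neutral conditions that leave the epoxides alone.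

**Step 5**
Reactants: 8 (3Z,7R,8R,11R)-7,8:11,12-diepoxy-1-[(4-methoxybenzyl)oxy]-8,12-dimethyl-4-(triethylsilyloxy)tridec-3-ene
Product: 10 (3R,5aR,6R,9aR)-3-hydroxy-6-{2-[(4-methoxybenzyl)oxy]ethyl}-2,2,5a-trimethyloctahydro-1-benzoxepin-7(2H)-one, via trimethylsilyl ether 9 (not isolated)
Conditions: Me3SiOTf, 2,6-di-tert-butyl-4-methylpyridine, CH2Cl2, −78 °C; aq NaHCO3; then PPTS, MeOH, rt
Reagents that add atoms: none
Why: silyl-triflate-promoted tandem oxacyclization/carbocyclization of a 1,5-diepoxide terminated by a silyl enol ether should close the left oxepane (O6–C7) and cyclohexanone (C11–C12) through a bicyclic epoxonium ion and a chair, with C11 set by inversion of the epoxide carbon and C12 by the (Z)-enol ether placing the side chain equatorial; mild acidic methanolysis then frees the C8 hydroxyl.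

**Step 6**
Reactants: 10 (3R,5aR,6R,9aR)-3-hydroxy-6-{2-[(4-methoxybenzyl)oxy]ethyl}-2,2,5a-trimethyloctahydro-1-benzoxepin-7(2H)-one
Product: 11 (3R,5aR,6R,9aR)-3-(tert-butyldimethylsilyloxy)-6-{2-[(4-methoxybenzyl)oxy]ethyl}-2,2,5a-trimethyloctahydro-1-benzoxepin-7(2H)-one
Conditions: tBuMe2SiOTf, 2,6-lutidine, CH2Cl2, −78 to 0 °C
Reagents that add atoms: tert-butyldimethylsilyl trifluoromethanesulfonate, CC(C)(C)[Si](C)(C)OS(=O)(=O)C(F)(F)F
Why: silyl triflate silylation of the hindered secondary C8 alcohol, giving a tert-butyldimethylsilyl ether that should outlast the later methanolysis of the small silyl group on O-19 and so keep C8 distinct from C19.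

**Step 7**
Reactants: 11 (3R,5aR,6R,9aR)-3-(tert-butyldimethylsilyloxy)-6-{2-[(4-methoxybenzyl)oxy]ethyl}-2,2,5a-trimethyloctahydro-1-benzoxepin-7(2H)-one
Product: 12 (3R,5aR,6S,9aR)-3-(tert-butyldimethylsilyloxy)-6-{2-[(4-methoxybenzyl)oxy]ethyl}-2,2,5a-trimethyl-7-methylidenedecahydro-1-benzoxepine
Conditions: Ph3PCH3Br, KOtBu, toluene, rt to 80 °C
Reagents that add atoms: methyltriphenylphosphonium bromide, C[P+](c1ccccc1)(c1ccccc1)c1ccccc1.[Br-]
Why: Wittig methylenation with the salt-free ylide should convert the hindered α-branched cyclohexanone into the C2=C1 exocyclic alkene, and any enolisation returns the more stable equatorial C12 epimer.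

**Step 8**
Reactants: 12 (3R,5aR,6S,9aR)-3-(tert-butyldimethylsilyloxy)-6-{2-[(4-methoxybenzyl)oxy]ethyl}-2,2,5a-trimethyl-7-methylidenedecahydro-1-benzoxepine
Product: 13 2-[(3R,5aR,6S,9aR)-3-(tert-butyldimethylsilyloxy)-2,2,5a-trimethyl-7-methylidenedecahydro-1-benzoxepin-6-yl]ethanol
Conditions: DDQ, CH2Cl2/pH 7 buffer, 0 °C
Reagents that add atoms: none
Why: oxidative PMB ether cleavage by benzylic hydride abstraction, which should not touch the isolated 1,1-disubstituted alkene or the silyl ether.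

**Step 9**
Reactants: 13 2-[(3R,5aR,6S,9aR)-3-(tert-butyldimethylsilyloxy)-2,2,5a-trimethyl-7-methylidenedecahydro-1-benzoxepin-6-yl]ethanol
Product: 14 [(3R,5aR,6S,9aR)-3-(tert-butyldimethylsilyloxy)-2,2,5a-trimethyl-7-methylidenedecahydro-1-benzoxepin-6-yl]acetaldehyde (C14 aldehyde)
Conditions: Dess–Martin periodinane, NaHCO3, CH2Cl2, 0 °C to rt
Reagents that add atoms: none
Why: Dess–Martin oxidation of the primary alcohol under buffered conditions should give the aldehyde without over-oxidation or migration of the exocyclic alkene.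

**Step 10**
Reactants: 2 (5R,6R,9R)-5,6:9,10-diepoxy-6,10-dimethylundecan-2-one; 14 [(3R,5aR,6S,9aR)-3-(tert-butyldimethylsilyloxy)-2,2,5a-trimethyl-7-methylidenedecahydro-1-benzoxepin-6-yl]acetaldehyde
Product: 16 (7R,8R,11R)-1-[(3R,5aR,6S,9aR)-3-(tert-butyldimethylsilyloxy)-2,2,5a-trimethyl-7-methylidenedecahydro-1-benzoxepin-6-yl]-7,8:11,12-diepoxy-2-hydroxy-8,12-dimethyltridecan-4-one (both C14 carbinol epimers), via lithium enolate 15 (not isolated)
Conditions: 2 (1.3 equiv), LiN(iPr)2, THF, −78 °C; then 14, −78 °C; AcOH quench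
Reagents that add atoms: none
Why: aldol addition of the kinetic lithium enolate of the methyl ketone, whose tight lithium aldolate resists retro-aldol cleavage and proton transfer to the valuable aldehyde, forms the C14–C15 bond at −78 °C without touching the epoxides, the silyl ether or the alkene, and the carbinol configuration is erased in step 11.

**Step 11**
Reactants: 16 (7R,8R,11R)-1-[(3R,5aR,6S,9aR)-3-(tert-butyldimethylsilyloxy)-2,2,5a-trimethyl-7-methylidenedecahydro-1-benzoxepin-6-yl]-7,8:11,12-diepoxy-2-hydroxy-8,12-dimethyltridecan-4-one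
Product: 18 (2E,7R,8R,11R)-1-[(3R,5aR,6S,9aR)-3-(tert-butyldimethylsilyloxy)-2,2,5a-trimethyl-7-methylidenedecahydro-1-benzoxepin-6-yl]-7,8:11,12-diepoxy-8,12-dimethyltridec-2-en-4-one, via mesylate 17 (not isolated)
Conditions: MsCl, Et3N, CH2Cl2, 0 °C to rt
Reagents that add atoms: none
Why: mesylation and E1cB elimination should give the (E)-C14=C15 enone under the non-acidic conditions already used in step 3.

**Step 12**
Reactants: 18 (2E,7R,8R,11R)-1-[(3R,5aR,6S,9aR)-3-(tert-butyldimethylsilyloxy)-2,2,5a-trimethyl-7-methylidenedecahydro-1-benzoxepin-6-yl]-7,8:11,12-diepoxy-8,12-dimethyltridec-2-en-4-one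
Product: 19 (3Z,7R,8R,11R)-1-[(3R,5aR,6S,9aR)-3-(tert-butyldimethylsilyloxy)-2,2,5a-trimethyl-7-methylidenedecahydro-1-benzoxepin-6-yl]-7,8:11,12-diepoxy-8,12-dimethyl-4-(triethylsilyloxy)tridec-3-ene
Conditions: RhCl(PPh3)3 (2 mol%), Et3SiH, THF, 50 °C
Reagents that add atoms: triethylsilane, CC[SiH](CC)CC
Why: rhodium-catalysed 1,4-hydrosilylation of the s-cis enone should give the C15=C25 enol ether regiospecifically and with (Z) geometry, the conjugated enone reacting much faster than the hindered exocyclic alkene.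

**Step 13**
Reactants: 19 (3Z,7R,8R,11R)-1-[(3R,5aR,6S,9aR)-3-(tert-butyldimethylsilyloxy)-2,2,5a-trimethyl-7-methylidenedecahydro-1-benzoxepin-6-yl]-7,8:11,12-diepoxy-8,12-dimethyl-4-(triethylsilyloxy)tridec-3-ene
Product: 21 (3R,5aR,6R,9aR)-6-{2-[(3R,5aR,6S,9aR)-3-(tert-butyldimethylsilyloxy)-2,2,5a-trimethyl-7-methylidenedecahydro-1-benzoxepin-6-yl]ethyl}-3-hydroxy-2,2,5a-trimethyloctahydro-1-benzoxepin-7(2H)-one, via trimethylsilyl ether 20 (not isolated)
Conditions: Me3SiOTf, 2,6-di-tert-butyl-4-methylpyridine, CH2Cl2, −78 °C; aq NaHCO3; then PPTS, MeOH, 0 °C to rt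
Reagents that add atoms: none
Why: Me3Si+ silylates the oxygen of the terminal C19/C20 epoxide, the oxygen of the C16/C22 epoxide (O21) opens it at the tertiary carbon C20 to give a bicyclic epoxonium ion, and the enol ether carbon C15 opens that ion at the tertiary carbon C16 with inversion, the C25 silyloxycarbenium ion then collapsing to the ketone by loss of Et3SiOTf. The closest known reaction type is the silyl-triflate-promoted tandem oxacyclization/carbocyclization of 1,5-diepoxides terminated by a silyl enol ether, which step 5 rehearses on a simpler chain. The oxepane (O21, C20, C19, C18, C17, C16, C22) closes by endo attack on the C19/C20 epoxide and is seven-membered once the C16–O21 bond breaks (net 7-endo), and the cyclohexanone (C15, C16, C22, C23, C24, C25) closes by 6-endo opening of the epoxonium ion through a chair. C16 is set by stereospecific inversion of the (16R)-epoxide carbon, which with the retained C22–O21 bond gives the trans ring fusion, and C15 by the (Z)-enol ether in the chair, which puts the C14 chain equatorial and H-15 anti to the C16 methyl; C19 and C22 are carried over from the epoxides. The step needs activation of the terminal rather than the internal epoxide, C- rather than O-attack of the enol ether, and no involvement of the C1=C2 alkene or the C8 silyl ether; the more accessible terminal epoxide, the six-membered chair, the hindered pyridine buffer at −78 °C and the distance of the left bicycle from the cationic centres should secure these. The acidic methanolysis removes whichever small silyl group (Me3Si or Et3Si) sits on O-19 while the C8 tert-butyldimethylsilyl ether stays.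

**Step 14**
Reactants: 21 (3R,5aR,6R,9aR)-6-{2-[(3R,5aR,6S,9aR)-3-(tert-butyldimethylsilyloxy)-2,2,5a-trimethyl-7-methylidenedecahydro-1-benzoxepin-6-yl]ethyl}-3-hydroxy-2,2,5a-trimethyloctahydro-1-benzoxepin-7(2H)-one
Product: 22 (3R,5aR,6R,7S,9aR)-6-{2-[(3R,5aR,6S,9aR)-3-(tert-butyldimethylsilyloxy)-2,2,5a-trimethyl-7-methylidenedecahydro-1-benzoxepin-6-yl]ethyl}-2,2,5a,7-tetramethyldecahydro-1-benzoxepine-3,7-diol
Conditions: MeMgBr (excess), THF, −78 to 0 °C; aq NH4Cl
Reagents that add atoms: methylmagnesium bromide, C[Mg]Br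
Why: Grignard 1,2-addition after deprotonation of the C19 hydroxyl should come from the equatorial direction because the axial path to C25 is blocked by the syn-axial C16 methyl, which sets C25 (S) with the hydroxyl axial and the new methyl equatorial.

**Step 15**
Reactants: 22 (3R,5aR,6R,7S,9aR)-6-{2-[(3R,5aR,6S,9aR)-3-(tert-butyldimethylsilyloxy)-2,2,5a-trimethyl-7-methylidenedecahydro-1-benzoxepin-6-yl]ethyl}-2,2,5a,7-tetramethyldecahydro-1-benzoxepine-3,7-diol
Product: 23 (3R,5aR,6R,7S,9aR)-6-{2-[(3R,5aR,6S,9aR)-3-(tert-butyldimethylsilyloxy)-2,2,5a-trimethyl-7-methylidenedecahydro-1-benzoxepin-6-yl]ethyl}-2,2,5a,7-tetramethyldecahydro-1-benzoxepine-3,7-diyl diacetate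
Conditions: Ac2O, DMAP, Et3N, CH2Cl2, rt to 40 °C
Reagents that add atoms: acetic anhydride, CC(=O)OC(C)=O
Why: DMAP-catalysed acylation through the N-acetylpyridinium ion should acetylate the secondary C19 hydroxyl and, more slowly, the tertiary axial C25 hydroxyl, while C8 stays masked as its silyl ether.

**Step 16**
Reactants: 23 (3R,5aR,6R,7S,9aR)-6-{2-[(3R,5aR,6S,9aR)-3-(tert-butyldimethylsilyloxy)-2,2,5a-trimethyl-7-methylidenedecahydro-1-benzoxepin-6-yl]ethyl}-2,2,5a,7-tetramethyldecahydro-1-benzoxepine-3,7-diyl diacetate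
Product: 24 (3R,5aR,6R,7S,9aR)-6-{2-[(3R,5aR,6S,9aR)-3-hydroxy-2,2,5a-trimethyl-7-methylidenedecahydro-1-benzoxepin-6-yl]ethyl}-2,2,5a,7-tetramethyldecahydro-1-benzoxepine-3,7-diyl diacetate (CNP0412606.2)
Conditions: HF·pyridine, pyridine, THF, 0 °C to rt
Reagents that add atoms: none
Why: fluoride cleavage of the tert-butyldimethylsilyl ether under pyridine-buffered conditions should free the C8 hydroxyl without hydrolysing either acetate or protonating the exocyclic alkene.

**Compound list**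
1 | geranylacetone, (5E)-6,10-dimethylundeca-5,9-dien-2-one | CC(C)=CCC/C(C)=C/CCC(C)=O | starting material
2 | (5R,6R,9R)-5,6:9,10-diepoxy-6,10-dimethylundecan-2-one | CC(=O)CC[C@H]1O[C@]1(C)CC[C@H]1OC1(C)C | intermediate
3 | 2-[(4-methoxybenzyl)oxy]acetaldehyde | COc1ccc(COCC=O)cc1 | starting material
4 | sodium (5R,6R,9R)-5,6:9,10-diepoxy-6,10-dimethylundec-1-en-2-olate (kinetic sodium enolate of 2) | C=C([O-])CC[C@H]1O[C@]1(C)CC[C@H]1OC1(C)C.[Na+] | intermediate
5 | (7R,8R,11R)-7,8:11,12-diepoxy-2-hydroxy-1-[(4-methoxybenzyl)oxy]-8,12-dimethyltridecan-4-one (C2 epimers) | COc1ccc(COCC(O)CC(=O)CC[C@H]2O[C@]2(C)CC[C@H]2OC2(C)C)cc1 | intermediate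
6 | 2-O-methanesulfonate of 5 | COc1ccc(COCC(OS(C)(=O)=O)CC(=O)CC[C@H]2O[C@]2(C)CC[C@H]2OC2(C)C)cc1 | intermediate
7 | (2E,7R,8R,11R)-7,8:11,12-diepoxy-1-[(4-methoxybenzyl)oxy]-8,12-dimethyltridec-2-en-4-one | COc1ccc(COC/C=C/C(=O)CC[C@H]2O[C@]2(C)CC[C@H]2OC2(C)C)cc1 | intermediate
8 | (3Z,7R,8R,11R)-7,8:11,12-diepoxy-1-[(4-methoxybenzyl)oxy]-8,12-dimethyl-4-(triethylsilyloxy)tridec-3-ene | COc1ccc(COCC/C=C(\O[Si](CC)(CC)CC)CC[C@H]2O[C@]2(C)CC[C@H]2OC2(C)C)cc1 | intermediate
9 | (3R,5aR,6R,9aR)-6-{2-[(4-methoxybenzyl)oxy]ethyl}-2,2,5a-trimethyl-3-(trimethylsilyloxy)octahydro-1-benzoxepin-7(2H)-one | O=C1CC[C@H]2OC(C)(C)[C@H](O[Si](C)(C)C)CC[C@]2(C)[C@H]1CCOCc1ccc(OC)cc1 | intermediate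
10 | (3R,5aR,6R,9aR)-3-hydroxy-6-{2-[(4-methoxybenzyl)oxy]ethyl}-2,2,5a-trimethyloctahydro-1-benzoxepin-7(2H)-one | O=C1CC[C@H]2OC(C)(C)[C@H](O)CC[C@]2(C)[C@H]1CCOCc1ccc(OC)cc1 | intermediate
11 | (3R,5aR,6R,9aR)-3-(tert-butyldimethylsilyloxy)-6-{2-[(4-methoxybenzyl)oxy]ethyl}-2,2,5a-trimethyloctahydro-1-benzoxepin-7(2H)-one | O=C1CC[C@H]2OC(C)(C)[C@H](O[Si](C)(C)C(C)(C)C)CC[C@]2(C)[C@H]1CCOCc1ccc(OC)cc1 | intermediate
12 | (3R,5aR,6S,9aR)-3-(tert-butyldimethylsilyloxy)-6-{2-[(4-methoxybenzyl)oxy]ethyl}-2,2,5a-trimethyl-7-methylidenedecahydro-1-benzoxepine | C=C1CC[C@H]2OC(C)(C)[C@H](O[Si](C)(C)C(C)(C)C)CC[C@]2(C)[C@H]1CCOCc1ccc(OC)cc1 | intermediate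
13 | 2-[(3R,5aR,6S,9aR)-3-(tert-butyldimethylsilyloxy)-2,2,5a-trimethyl-7-methylidenedecahydro-1-benzoxepin-6-yl]ethanol | C=C1CC[C@H]2OC(C)(C)[C@H](O[Si](C)(C)C(C)(C)C)CC[C@]2(C)[C@H]1CCO | intermediate
14 | [(3R,5aR,6S,9aR)-3-(tert-butyldimethylsilyloxy)-2,2,5a-trimethyl-7-methylidenedecahydro-1-benzoxepin-6-yl]acetaldehyde | C=C1CC[C@H]2OC(C)(C)[C@H](O[Si](C)(C)C(C)(C)C)CC[C@]2(C)[C@H]1CC=O | intermediate
15 | lithium (5R,6R,9R)-5,6:9,10-diepoxy-6,10-dimethylundec-1-en-2-olate (kinetic lithium enolate of 2) | C=C([O-])CC[C@H]1O[C@]1(C)CC[C@H]1OC1(C)C.[Li+] | intermediate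
16 | C14 β-hydroxy C25 ketone: 1-(left bicycle)-7,8:11,12-diepoxy-2-hydroxy-8,12-dimethyltridecan-4-one (C14 epimers) | C=C1CC[C@H]2OC(C)(C)[C@H](O[Si](C)(C)C(C)(C)C)CC[C@]2(C)[C@H]1CC(O)CC(=O)CC[C@H]1O[C@]1(C)CC[C@H]1OC1(C)C | intermediate
17 | C14 methanesulfonate of 16 | C=C1CC[C@H]2OC(C)(C)[C@H](O[Si](C)(C)C(C)(C)C)CC[C@]2(C)[C@H]1CC(OS(C)(=O)=O)CC(=O)CC[C@H]1O[C@]1(C)CC[C@H]1OC1(C)C | intermediate
18 | (E)-C14=C15 enone: 1-(left bicycle)-7,8:11,12-diepoxy-8,12-dimethyltridec-2-en-4-one | C=C1CC[C@H]2OC(C)(C)[C@H](O[Si](C)(C)C(C)(C)C)CC[C@]2(C)[C@H]1C/C=C/C(=O)CC[C@H]1O[C@]1(C)CC[C@H]1OC1(C)C | intermediate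
19 | (Z)-C15=C25 triethylsilyl enol ether (cascade precursor) | C=C1CC[C@H]2OC(C)(C)[C@H](O[Si](C)(C)C(C)(C)C)CC[C@]2(C)[C@H]1CC/C=C(\O[Si](CC)(CC)CC)CC[C@H]1O[C@]1(C)CC[C@H]1OC1(C)C | intermediate
20 | C19 trimethylsilyl ether of 21 | C=C1CC[C@H]2OC(C)(C)[C@H](O[Si](C)(C)C(C)(C)C)CC[C@]2(C)[C@H]1CC[C@@H]1[C@@]2(C)CC[C@@H](O[Si](C)(C)C)C(C)(C)O[C@@H]2CCC1=O | intermediate
21 | C25 ketone with free C19 hydroxyl and C8 tert-butyldimethylsilyl ether (cascade product) | C=C1CC[C@H]2OC(C)(C)[C@H](O[Si](C)(C)C(C)(C)C)CC[C@]2(C)[C@H]1CC[C@@H]1[C@@]2(C)CC[C@@H](O)C(C)(C)O[C@@H]2CCC1=O | intermediate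
22 | C19,C25 diol with C8 tert-butyldimethylsilyl ether | C=C1CC[C@H]2OC(C)(C)[C@H](O[Si](C)(C)C(C)(C)C)CC[C@]2(C)[C@H]1CC[C@@H]1[C@@]2(C)CC[C@@H](O)C(C)(C)O[C@@H]2CC[C@]1(C)O | intermediate
23 | C19,C25 diacetate with C8 tert-butyldimethylsilyl ether | C=C1CC[C@H]2OC(C)(C)[C@H](O[Si](C)(C)C(C)(C)C)CC[C@]2(C)[C@H]1CC[C@@H]1[C@@]2(C)CC[C@@H](OC(C)=O)C(C)(C)O[C@@H]2CC[C@]1(C)OC(C)=O | intermediate
24 | CNP0412606.2 | C=C1CC[C@H]2OC(C)(C)[C@H](O)CC[C@]2(C)[C@H]1CC[C@@H]1[C@@]2(C)CC[C@@H](OC(C)=O)C(C)(C)O[C@@H]2CC[C@]1(C)OC(C)=O | target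

**Step count**
Total: 16 steps. Longest linear sequence: 16 steps (1 to 24; diepoxide 2 enters twice, in steps 2 and 10).

**Steps most likely to fail**

1. Step 13 (key cascade). The enol ether may lose its silyl group before the C15–C16 bond forms, a cationic intermediate or adventitious acid may engage the exocyclic C1=C2 alkene, or closure through a boat may erode the C15 configuration. The same reaction type is first run on the simpler chain in step 5. The fallback sets out from 10 and returns at 24; it builds the two bicycles in the opposite order, so that the cascade substrate carries neither the alkene nor a silyl ether. Hydroxy ketone 10 is used as the right bicycle. MeMgBr gives the PMB-protected diol F1, Ac2O/DMAP the diacetate F2, DDQ the primary alcohol F3, and Dess–Martin periodinane the C13 aldehyde F4. Aldol addition of lithium enolate 15 (made from 2 with LiN(iPr)2 as in step 10) gives the β-hydroxy ketone F5, and MsCl/Et3N gives, through the mesylate F6, the (E)-enone F7. RhCl(PPh3)3/Et3SiH then gives the (Z)-triethylsilyl enol ether F8. Me3SiOTf with 2,6-di-tert-butyl-4-methylpyridine, followed by PPTS/MeOH, gives through the trimethylsilyl ether F9 the hydroxy ketone F10, in which the left bicycle is closed last. Methylenation of the C2 ketone with Zn/CH2Br2/TiCl4, which spares the acetates and the free C8 hydroxyl, gives 24 directly.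

2. Step 12 (1,4-hydrosilylation). The rhodium hydride may isomerise or hydrosilylate the exocyclic alkene, or the (Z) geometry may erode on prolonged heating. The fallback sets out from 18 and returns at 19: conjugate reduction with stoichiometric [(Ph3P)CuH]6 in the presence of Et3SiCl (benzene/THF, rt), with the copper enolate trapped on oxygen. This hydride does not react with isolated alkenes and should again reduce through the s-cis enone.

3. Step 15 (acetylation). Acylation of the tertiary axial C25 hydroxyl, which is syn-axial to the C16 methyl, may stall, or elimination may set in on forcing. The fallback sets out from 22 and returns at 23: deprotonation with LiN(SiMe3)2 (2.2 equiv, THF, −78 °C) gives the dilithium dialkoxide F11, which is quenched with Ac2O, so that a preformed alkoxide rather than the neutral alcohol is acylated.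

**Further compounds**
F1 | step 13 | (3R,5aR,6R,7S,9aR)-6-{2-[(4-methoxybenzyl)oxy]ethyl}-2,2,5a,7-tetramethyldecahydro-1-benzoxepine-3,7-diol | COc1ccc(COCC[C@@H]2[C@@]3(C)CC[C@@H](O)C(C)(C)O[C@@H]3CC[C@]2(C)O)cc1
F2 | step 13 | 3,7-diacetate of F1 | COc1ccc(COCC[C@@H]2[C@@]3(C)CC[C@@H](OC(C)=O)C(C)(C)O[C@@H]3CC[C@]2(C)OC(C)=O)cc1
F3 | step 13 | (3R,5aR,6R,7S,9aR)-6-(2-hydroxyethyl)-2,2,5a,7-tetramethyldecahydro-1-benzoxepine-3,7-diyl diacetate | OCC[C@@H]1[C@@]2(C)CC[C@@H](OC(C)=O)C(C)(C)O[C@@H]2CC[C@]1(C)OC(C)=O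
F4 | step 13 | (3R,5aR,6R,7S,9aR)-2,2,5a,7-tetramethyl-6-(2-oxoethyl)decahydro-1-benzoxepine-3,7-diyl diacetate | O=CC[C@@H]1[C@@]2(C)CC[C@@H](OC(C)=O)C(C)(C)O[C@@H]2CC[C@]1(C)OC(C)=O
F5 | step 13 | C13 β-hydroxy C2 ketone from F4 and 15 (C13 epimers) | O=C(CC(O)C[C@@H]1[C@@]2(C)CC[C@@H](OC(C)=O)C(C)(C)O[C@@H]2CC[C@]1(C)OC(C)=O)CC[C@H]1O[C@]1(C)CC[C@H]1OC1(C)C
F6 | step 13 | C13 methanesulfonate of F5 | O=C(CC(OS(C)(=O)=O)C[C@@H]1[C@@]2(C)CC[C@@H](OC(C)=O)C(C)(C)O[C@@H]2CC[C@]1(C)OC(C)=O)CC[C@H]1O[C@]1(C)CC[C@H]1OC1(C)C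
F7 | step 13 | (E)-C12=C13 enone | O=C(/C=C/C[C@@H]1[C@@]2(C)CC[C@@H](OC(C)=O)C(C)(C)O[C@@H]2CC[C@]1(C)OC(C)=O)CC[C@H]1O[C@]1(C)CC[C@H]1OC1(C)C
F8 | step 13 | (Z)-C12=C2 triethylsilyl enol ether | CC[Si](CC)(CC)O/C(CC[C@H]1O[C@]1(C)CC[C@H]1OC1(C)C)=C\CC[C@@H]1[C@@]2(C)CC[C@@H](OC(C)=O)C(C)(C)O[C@@H]2CC[C@]1(C)OC(C)=O
F9 | step 13 | C2 ketone with C8 trimethylsilyl ether and right-half diacetate | O=C1CC[C@H]2OC(C)(C)[C@H](O[Si](C)(C)C)CC[C@]2(C)[C@H]1CC[C@@H]1[C@@]2(C)CC[C@@H](OC(C)=O)C(C)(C)O[C@@H]2CC[C@]1(C)OC(C)=O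
F10 | step 13 | C2 ketone with free C8 hydroxyl and right-half diacetate | O=C1CC[C@H]2OC(C)(C)[C@H](O)CC[C@]2(C)[C@H]1CC[C@@H]1[C@@]2(C)CC[C@@H](OC(C)=O)C(C)(C)O[C@@H]2CC[C@]1(C)OC(C)=O
F0 | step 12 | none | none
F11 | step 15 | dilithium C19,C25-dialkoxide of 22 | C=C1CC[C@H]2OC(C)(C)[C@H](O[Si](C)(C)C(C)(C)C)CC[C@]2(C)[C@H]1CC[C@@H]1[C@@]2(C)CC[C@@H]([O-])C(C)(C)O[C@@H]2CC[C@]1(C)[O-].[Li+].[Li+]
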